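## Structural features

The target is a drimane‑type sesquiterpene ether of isofraxidin: a decalin (ring A = C1–C5/C10, ring B = C5–C10; drimane numbering is used for all positions) whose C9 carries a CH2–O arm (C11) bound to O7 of 6,8‑dimethoxycoumarin. Ring A has the gem‑dimethyl carbon C4 between the acetoxy carbinol C3 and the ring‑fusion methine C5; ring B has an exocyclic methylene at C8 (C12) next to C9. Of the four stereocentres, C5 (H), C10 (quaternary, CH3) and C9 (H, CH2OAr) are contiguous. H‑5, the C10 methyl and the C9 arm lie on one face, so the decalin is cis‑fused, and the 3‑acetoxy group lies on the other face; the descriptors are 3S,5R,9R,10R. Fragile groups are the coumarin (lactone and enoate: base, hydride, organometallics, dissolving metal), the exocyclic alkene (acid isomerisation, hydrogenation), the acetate, and the aryl ether at a β‑branched primary carbon. The real difficulty is the cis ring fusion, which a chair–chair cyclisation of an all‑E polyene does not give, combined with the C9–C10 bond between a quaternary and a tertiary carbon. The key step exploits the fact that ring A is a disguised 4,4‑dimethylcyclohexa‑2,5‑dienone: C5 and C3 are its two β‑carbons, C10 an α‑carbon, C1 the carbonyl carbon. Ring B is closed by bonding the C10 enolate of that ring to C9 of a chain already fixed at C5.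

## Logic of the disconnections

25 → 24: the acetate C–O bond is cut last. This keeps the only base‑labile ester out of every earlier step; the forward step is a plain acylation of a hindered secondary alcohol.

24 → 23: the C3–H bond is cut (carbinol back to ketone). A C3 ketone lets the last stereocentre be set by hydride delivery on the finished cis‑decalin. The demand is attack from the face of H‑5 and the C10 methyl, and tolerance of the coumarin.

23 → 21 + 22: the C11–O aryl ether bond is cut. The coumarin then enters after all enolate, hydrazine and dissolving‑metal chemistry, and 21 has a single hydroxyl. The demand is substitution at a β‑branched primary carbon without elimination.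

21 → 16 (through 20, 19, 17): the C3 carbonyl is traced back to a C1 carbonyl with a C2=C3 double bond, a 1,3‑carbonyl transposition. The C1 carbonyl is what makes C10 nucleophilic in the key step, and the C2=C3 bond is the unused arm of the dienone, so no oxygen has to be introduced from outside and none removed separately. The demand is that each operation leaves the 1,1‑disubstituted alkene and the free primary alcohol alone.

16 → 13 (key): the C9–C10 bond is cut. This opens ring B, removes the quaternary centre and the cis fusion, and reduces the problem to a monocyclic ketone with one side chain. The demands are C‑alkylation by a hindered tetrasubstituted enolate at C9 and not at C12 or C11, with inversion at C9.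

13 → 8 + 9: the C8–C9 bond and the oxirane C–O bond are cut. C9 and C11 come from a two‑carbon aldehyde, C8 and C12 from a 2‑bromoalkene, and C9 becomes the only stereocentre to be set by a reagent. The demands are aldehyde‑selective coupling in the presence of a ketone and catalyst control at C9.

8 → 6 → 3 + 2: the C10–CH3 bond, then the C5–C6 bond are cut. This leads to an achiral, symmetrical dienone and a four‑carbon iodide; C5 is set by a catalyst, and the methyl goes in at the only enolisable position. The demands are enantioface control in the conjugate addition and mono‑methylation.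

2 → 1: the C–I bond is cut; a routine alcohol‑to‑iodide exchange on a purchased bromoalkenol.

## Other disconnections considered

Alternative 1: the first that comes to mind is the biomimetic cut of C4–C5 and C9–C10 in one cationic bicyclisation. The forward key step is Lewis‑acid opening of the (S)‑epoxide of the (2E,6Z)‑configured farnesyl ether A1, which would give 24 directly. The cis fusion then depends on stereospecific anti addition across a Z trisubstituted alkene; a tertiary cation at C10 that lives long enough to rotate would lose that information. Proton loss from the C8 cation can give three alkene isomers. The Lewis acid must also coexist with an electron‑rich aryl ether and a coumarin, and the (2E,6Z) dienol precursor is not an article of commerce. The chosen plan fixes the ring fusion by a tether and not by alkene geometry.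

Alternative 2: the same C9–C10 bond with reversed polarity, an intramolecular Hosomi–Sakurai addition of the (Z)‑allylsilane A2 to its 3,5,5‑trimethylcyclohexenone, would give the cis‑decalone A3. It is regiosecure and delivers the exocyclic methylene directly. It places the ring‑A carbonyl at C2, where the target has CH2, and leaves C3 without oxygen, so an α′‑oxygenation before and a deoxygenation after the key step are needed. No catalytic entry to the C5 stereocentre of A2 was found, and the allylsilane cannot be present during the allylic oxidation that makes the enone. The step count was estimated at sixteen or more, against thirteen for the chosen plan.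

Alternative 3: ring B closed at C5–C6 by desymmetrising a 4‑methyl‑4‑alkylcyclohexadienone. Ring opening of the cyclopropanol in A4 gives a β‑keto radical that adds 6‑exo to one enone arm. The oxygen is at C3 from the start and the C8 ketone is ready for methylenation. The bond is formed by axial attack at C5, which fixes the chair of ring B in which the C10 methyl is equatorial; the equatorial C11 arm then ends anti to the methyl. The expected product is A5, the C9 epimer of what is needed, and C9 would have to be installed beforehand with an auxiliary.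

Key step: step 6

Remark on the chemistry: the sense of induction of the two chiral catalysts (steps 2 and 4) is assigned by analogy with their standard substrates; both ligand antipodes are available and the one giving the stated configuration is meant. The route is a proposal and has not been run.

## Route

Step 1
Reactants: 1 3‑bromobut‑3‑en‑1‑ol
Product: 2 2‑bromo‑4‑iodobut‑1‑ene
Conditions: I2, PPh3, imidazole, CH2Cl2, 0 °C → rt
Reagents that add atoms: iodine, II
Why: Appel‑type iodination of a primary alcohol; the vinyl bromide is inert.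

Step 2
Reactants: 2 2‑bromo‑4‑iodobut‑1‑ene; 3 4,4‑dimethylcyclohexa‑2,5‑dien‑1‑one
Product: 6 (5R)‑5‑(3‑bromobut‑3‑en‑1‑yl)‑4,4‑dimethylcyclohex‑2‑en‑1‑one, via bis(3‑bromobut‑3‑en‑1‑yl)zinc 4 (not isolated), via zinc enolate 5 (not isolated)
Conditions: (i) 2, Et2Zn (neat), CuI (cat.), 50 °C, then volatiles removed; (ii) Cu(OTf)2 (2 mol %), (S,R,R)‑BINOL bis(1‑phenylethyl)amine phosphoramidite (4 mol %), toluene, −30 °C, 3; 1 M HCl
Reagents that add atoms: none
Why: Iodine–zinc exchange gives the dialkylzinc, which adds 1,4 under copper–phosphoramidite catalysis (enantioselective conjugate addition to a cyclohexadienone). The two enone arms of 3 are equivalent, so only enantioface selection is needed; it sets C5 (R). The resulting dienolate is not an acceptor, so a second addition should not occur.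

Step 3
Reactants: 6 (5R)‑5‑(3‑bromobut‑3‑en‑1‑yl)‑4,4‑dimethylcyclohex‑2‑en‑1‑one
Product: 8 (5R,6R)‑5‑(3‑bromobut‑3‑en‑1‑yl)‑4,4,6‑trimethylcyclohex‑2‑en‑1‑one, via lithium enolate 7 (not isolated)
Conditions: LDA (1.05 equiv), THF, −78 °C; MeI, −78 → −30 °C
Reagents that add atoms: iodomethane, CI
Why: C6–H2 of the ring is the only enolisable position (C2 is vinylic, C4 quaternary), so enolate methylation is regiospecific. The methyl should enter anti to the C5 chain (trans isomer shown); the C6 centre is re‑enolised in step 6, so the minor cis isomer converges.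

Step 4
Reactants: 8 (5R,6R)‑5‑(3‑bromobut‑3‑en‑1‑yl)‑4,4,6‑trimethylcyclohex‑2‑en‑1‑one; 9 {[tert‑butyl(dimethyl)silyl]oxy}acetaldehyde
Product: 11 (5R,6R)‑5‑[(4S)‑5‑{[tert‑butyl(dimethyl)silyl]oxy}‑4‑hydroxy‑3‑methylidenepentyl]‑4,4,6‑trimethylcyclohex‑2‑en‑1‑one, via trimethylsilyl ether 10 (not isolated)
Conditions: 9, CrCl2 (10 mol %), chiral oxazoline–sulfonamide ligand (11 mol %, antipode giving 4S), NiCl2·(2,9‑dimethylphenanthroline) (2 mol %), Mn, TMSCl, LiCl, MeCN, rt; then K2CO3, MeOH, 0 °C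
Reagents that add atoms: none
Why: Catalytic asymmetric Nozaki–Hiyama–Kishi coupling of a 2‑bromoalkene with an aldehyde; the alkenylchromium species adds to aldehydes and leaves the ring ketone alone. The ligand sets the carbinol (future C9) as S, remote from and independent of the ring stereocentres.

Step 5
Reactants: 11 (5R,6R)‑5‑[(4S)‑5‑{[tert‑butyl(dimethyl)silyl]oxy}‑4‑hydroxy‑3‑methylidenepentyl]‑4,4,6‑trimethylcyclohex‑2‑en‑1‑one
Product: 13 (5R,6R)‑4,4,6‑trimethyl‑5‑{3‑[(2R)‑oxiran‑2‑yl]but‑3‑en‑1‑yl}cyclohex‑2‑en‑1‑one, via methanesulfonate 12 (not isolated)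
Conditions: Ms2O, Et3N, CH2Cl2, −20 °C; then TBAF, THF, 0 °C → rt
Reagents that add atoms: none
Why: Sulfonylation of the secondary alcohol, then fluoride desilylation; the primary alkoxide displaces the mesylate (3‑exo‑tet Williamson closure) with inversion, turning the 4S carbinol into the (R)‑oxirane.

Step 6
Reactants: 13 (5R,6R)‑4,4,6‑trimethyl‑5‑{3‑[(2R)‑oxiran‑2‑yl]but‑3‑en‑1‑yl}cyclohex‑2‑en‑1‑one
Product: 16 (4aS,8R,8aR)‑8‑(hydroxymethyl)‑4,4,8a‑trimethyl‑7‑methylidene‑4a,5,6,7,8,8a‑hexahydronaphthalen‑1(4H)‑one, via potassium enolate 14 (not isolated), via potassium alkoxide 15 (not isolated)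
Conditions: KHMDS (1.2 equiv), THF, −78 → 40 °C; aq. NH4Cl
Reagents that add atoms: none
Why: KHMDS removes the only enolisable proton (H‑10; C2 is vinylic, C4 quaternary), and the tetrasubstituted potassium enolate attacks the oxirane at its allylic carbon C9 from the rear; the closest known reaction type is the Stork epoxynitrile cyclisation and its ketone‑enolate analogues. Ring B closes in the 6‑exo‑tet mode (new bond C9–C10, tether C6–C7–C8 on C5), the breaking C–O bond staying outside the new ring. C10: the short tether can bring C9 only to the face of the planar enolate on which C6 already stands, so the fusion is cis and the methyl ends syn to H‑5. C9: SN2 inversion at the (R)‑oxirane carbon is stereospecific and gives 9R with the CH2O arm syn to the C10 methyl; in that transition state H‑9 points over ring A and C11 is tied back in the oxirane. The selectivity needed is C9 over C12 (SN2′, a 6‑endo closure) and over C11 (7‑endo). The collinear exo trajectory, the vinyl activation of C9 and the hard potassium enolate should favour direct substitution. O‑alkylation would need an eight‑membered ring.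

Step 7
Reactants: 16 (4aS,8R,8aR)‑8‑(hydroxymethyl)‑4,4,8a‑trimethyl‑7‑methylidene‑4a,5,6,7,8,8a‑hexahydronaphthalen‑1(4H)‑one
Product: 17 (2S,3S,4aS,8R,8aR)‑2,3‑epoxy‑8‑(hydroxymethyl)‑4,4,8a‑trimethyl‑7‑methylidene‑3,4,4a,5,6,7,8,8a‑octahydronaphthalen‑1(2H)‑one
Conditions: 30 % H2O2, NaOH (cat.), MeOH, 0 °C
Reagents that add atoms: hydrogen peroxide, OO
Why: Nucleophilic (Weitz–Scheffer) epoxidation touches only the enone; the isolated methylene is inert. The oxirane is expected on the face of the C8a methyl and H‑4a, but its configuration is erased in step 9.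

Step 8
Reactants: 17 (2S,3S,4aS,8R,8aR)‑2,3‑epoxy‑8‑(hydroxymethyl)‑4,4,8a‑trimethyl‑7‑methylidene‑3,4,4a,5,6,7,8,8a‑octahydronaphthalen‑1(2H)‑one
Product: 19 (2R,4aR,5R,8aR)‑5‑(hydroxymethyl)‑1,1,4a‑trimethyl‑6‑methylidene‑1,2,4a,5,6,7,8,8a‑octahydronaphthalen‑2‑ol, via epoxy hydrazone 18 (not isolated)
Conditions: N2H4·H2O, AcOH (cat.), MeOH, 0 °C → rt
Reagents that add atoms: none
Why: Wharton transposition: the epoxy hydrazone opens to an allylic alcohol with loss of N2. This removes the C1 oxygen and places oxygen on C3 in one operation, with the alkene at C1=C2.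

Step 9
Reactants: 19 (2R,4aR,5R,8aR)‑5‑(hydroxymethyl)‑1,1,4a‑trimethyl‑6‑methylidene‑1,2,4a,5,6,7,8,8a‑octahydronaphthalen‑2‑ol
Product: 20 (4aR,5R,8aR)‑5‑(hydroxymethyl)‑1,1,4a‑trimethyl‑6‑methylidene‑4a,5,6,7,8,8a‑hexahydronaphthalen‑2(1H)‑one
Conditions: MnO2, CH2Cl2, rt
Reagents that add atoms: none
Why: Activated MnO2 oxidises the allylic secondary alcohol and leaves the saturated primary alcohol; the enone formed has no enolisable position.

Step 10
Reactants: 20 (4aR,5R,8aR)‑5‑(hydroxymethyl)‑1,1,4a‑trimethyl‑6‑methylidene‑4a,5,6,7,8,8a‑hexahydronaphthalen‑2(1H)‑one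
Product: 21 (4aR,5R,8aR)‑5‑(hydroxymethyl)‑1,1,4a‑trimethyl‑6‑methylidene‑3,4,4a,5,6,7,8,8a‑octahydronaphthalen‑2(1H)‑one
Conditions: Li, NH3(l), THF, t‑BuOH (1 equiv), −78 °C; NH4Cl
Reagents that add atoms: none
Why: Dissolving‑metal conjugate reduction of the enone stops at the enolate, which is protonated on quench; the isolated 1,1‑disubstituted alkene is not reduced and no stereocentre is formed.

Step 11
Reactants: 21 (4aR,5R,8aR)‑5‑(hydroxymethyl)‑1,1,4a‑trimethyl‑6‑methylidene‑3,4,4a,5,6,7,8,8a‑octahydronaphthalen‑2(1H)‑one; 22 isofraxidin (7‑hydroxy‑6,8‑dimethoxy‑2H‑chromen‑2‑one)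
Product: 23 6,8‑dimethoxy‑7‑{[(1R,4aR,8aR)‑5,5,8a‑trimethyl‑2‑methylidene‑6‑oxodecahydronaphthalen‑1‑yl]methoxy}‑2H‑chromen‑2‑one
Conditions: 22, PPh3, DIAD, THF, 0 °C → rt
Reagents that add atoms: none
Why: Mitsunobu etherification of the only hydroxyl with an acidic phenol; the ketone is a spectator.

Step 12
Reactants: 23 6,8‑dimethoxy‑7‑{[(1R,4aR,8aR)‑5,5,8a‑trimethyl‑2‑methylidene‑6‑oxodecahydronaphthalen‑1‑yl]methoxy}‑2H‑chromen‑2‑one
Product: 24 7‑{[(1R,4aR,6S,8aR)‑6‑hydroxy‑5,5,8a‑trimethyl‑2‑methylidenedecahydronaphthalen‑1‑yl]methoxy}‑6,8‑dimethoxy‑2H‑chromen‑2‑one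
Conditions: NaBH4, MeOH–CH2Cl2, −20 → 0 °C
Reagents that add atoms: none
Why: Hydride should attack C3 from the face of H‑5 and the C10 methyl. In the chair with C6 equatorial this is unhindered axial attack; in the other chair the opposite face is blocked by the axial C5–C6 bond. Either way the hydroxyl ends syn to C6 (3S). The coumarin lactone is not reduced under these conditions.

Step 13
Reactants: 24 7‑{[(1R,4aR,6S,8aR)‑6‑hydroxy‑5,5,8a‑trimethyl‑2‑methylidenedecahydronaphthalen‑1‑yl]methoxy}‑6,8‑dimethoxy‑2H‑chromen‑2‑one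
Product: 25 (2S,4aR,5R,8aR)‑5‑{[(6,8‑dimethoxy‑2‑oxo‑2H‑chromen‑7‑yl)oxy]methyl}‑1,1,4a‑trimethyl‑6‑methylidenedecahydronaphthalen‑2‑yl acetate (target)
Conditions: Ac2O, pyridine, DMAP (cat.), CH2Cl2, rt
Reagents that add atoms: acetic anhydride, CC(=O)OC(C)=O
Why: DMAP‑catalysed acetylation of the hindered secondary alcohol with retention; nothing else in the molecule is acylated.

## Compound list

1 | 3‑bromobut‑3‑en‑1‑ol | OCCC(Br)=C | starting material
2 | 2‑bromo‑4‑iodobut‑1‑ene | ICCC(Br)=C | intermediate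
3 | 4,4‑dimethylcyclohexa‑2,5‑dien‑1‑one | O=C1C=CC(C)(C)C=C1 | starting material
4 | bis(3‑bromobut‑3‑en‑1‑yl)zinc | C=C(Br)CC[Zn]CCC(Br)=C | intermediate
5 | zinc enolate of 6 (O–Zn–alkyl, C1=C6 and C2=C3 double bonds) | C=C(Br)CC[Zn]OC1=C[C@@H](CCC(Br)=C)C(C)(C)C=C1 | intermediate
6 | (5R)‑5‑(3‑bromobut‑3‑en‑1‑yl)‑4,4‑dimethylcyclohex‑2‑en‑1‑one | C=C(Br)CC[C@H]1C(C)(C)C=CC(=O)C1 | intermediate
7 | lithium enolate of 6 (O–Li, C1=C6 and C2=C3 double bonds) | [Li]OC1=C[C@@H](CCC(Br)=C)C(C)(C)C=C1 | intermediate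
8 | (5R,6R)‑5‑(3‑bromobut‑3‑en‑1‑yl)‑4,4,6‑trimethylcyclohex‑2‑en‑1‑one | C=C(Br)CC[C@H]1C(C)(C)C=CC(=O)[C@@H]1C | intermediate
9 | {[tert‑butyl(dimethyl)silyl]oxy}acetaldehyde | O=CCO[Si](C)(C)C(C)(C)C | starting material
10 | trimethylsilyl ether of 11 | C=C(CC[C@H]1C(C)(C)C=CC(=O)[C@@H]1C)[C@H](O[Si](C)(C)C)CO[Si](C)(C)C(C)(C)C | intermediate
11 | (5R,6R)‑5‑[(4S)‑5‑{[tert‑butyl(dimethyl)silyl]oxy}‑4‑hydroxy‑3‑methylidenepentyl]‑4,4,6‑trimethylcyclohex‑2‑en‑1‑one | C=C(CC[C@H]1C(C)(C)C=CC(=O)[C@@H]1C)[C@H](O)CO[Si](C)(C)C(C)(C)C | intermediate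
12 | (2S)‑1‑{[tert‑butyl(dimethyl)silyl]oxy}‑3‑methylidene‑5‑[(1R,2R)‑2,6,6‑trimethyl‑3‑oxocyclohex‑4‑en‑1‑yl]pentan‑2‑yl methanesulfonate | C=C(CC[C@H]1C(C)(C)C=CC(=O)[C@@H]1C)[C@H](OS(C)(=O)=O)CO[Si](C)(C)C(C)(C)C | intermediate
13 | (5R,6R)‑4,4,6‑trimethyl‑5‑{3‑[(2R)‑oxiran‑2‑yl]but‑3‑en‑1‑yl}cyclohex‑2‑en‑1‑one | C=C(CC[C@H]1C(C)(C)C=CC(=O)[C@@H]1C)[C@@H]2CO2 | intermediate
14 | potassium enolate of 13 (O–K, C1=C6 and C2=C3 double bonds) | [K]OC1=C(C)[C@@H](CCC(=C)[C@@H]2CO2)C(C)(C)C=C1 | intermediate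
15 | potassium alkoxide of 16 | C=C1CC[C@H]2C(C)(C)C=CC(=O)[C@@]2(C)[C@@H]1CO[K] | intermediate
16 | (4aS,8R,8aR)‑8‑(hydroxymethyl)‑4,4,8a‑trimethyl‑7‑methylidene‑4a,5,6,7,8,8a‑hexahydronaphthalen‑1(4H)‑one | C=C1CC[C@H]2C(C)(C)C=CC(=O)[C@@]2(C)[C@@H]1CO | intermediate
17 | (2S,3S,4aS,8R,8aR)‑2,3‑epoxy‑8‑(hydroxymethyl)‑4,4,8a‑trimethyl‑7‑methylidene‑3,4,4a,5,6,7,8,8a‑octahydronaphthalen‑1(2H)‑one | C=C1CC[C@H]2C(C)(C)[C@@H]3O[C@@H]3C(=O)[C@@]2(C)[C@@H]1CO | intermediate
18 | hydrazone of 17 (C1=N–NH2) | C=C1CC[C@H]2C(C)(C)[C@@H]3O[C@@H]3C(=NN)[C@@]2(C)[C@@H]1CO | intermediate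
19 | (2R,4aR,5R,8aR)‑5‑(hydroxymethyl)‑1,1,4a‑trimethyl‑6‑methylidene‑1,2,4a,5,6,7,8,8a‑octahydronaphthalen‑2‑ol | C=C1CC[C@H]2C(C)(C)[C@H](O)C=C[C@@]2(C)[C@@H]1CO | intermediate
20 | (4aR,5R,8aR)‑5‑(hydroxymethyl)‑1,1,4a‑trimethyl‑6‑methylidene‑4a,5,6,7,8,8a‑hexahydronaphthalen‑2(1H)‑one | C=C1CC[C@H]2C(C)(C)C(=O)C=C[C@@]2(C)[C@@H]1CO | intermediate
21 | (4aR,5R,8aR)‑5‑(hydroxymethyl)‑1,1,4a‑trimethyl‑6‑methylidene‑3,4,4a,5,6,7,8,8a‑octahydronaphthalen‑2(1H)‑one | C=C1CC[C@H]2C(C)(C)C(=O)CC[C@@]2(C)[C@@H]1CO | intermediate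
22 | isofraxidin (7‑hydroxy‑6,8‑dimethoxy‑2H‑chromen‑2‑one) | COc1cc2ccc(=O)oc2c(OC)c1O | starting material
23 | 6,8‑dimethoxy‑7‑{[(1R,4aR,8aR)‑5,5,8a‑trimethyl‑2‑methylidene‑6‑oxodecahydronaphthalen‑1‑yl]methoxy}‑2H‑chromen‑2‑one | C=C1CC[C@H]2C(C)(C)C(=O)CC[C@@]2(C)[C@@H]1COc1c(OC)cc2ccc(=O)oc2c1OC | intermediate
24 | 7‑{[(1R,4aR,6S,8aR)‑6‑hydroxy‑5,5,8a‑trimethyl‑2‑methylidenedecahydronaphthalen‑1‑yl]methoxy}‑6,8‑dimethoxy‑2H‑chromen‑2‑one | C=C1CC[C@H]2C(C)(C)[C@@H](O)CC[C@@]2(C)[C@@H]1COc1c(OC)cc2ccc(=O)oc2c1OC | intermediate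
25 | (2S,4aR,5R,8aR)‑5‑{[(6,8‑dimethoxy‑2‑oxo‑2H‑chromen‑7‑yl)oxy]methyl}‑1,1,4a‑trimethyl‑6‑methylidenedecahydronaphthalen‑2‑yl acetate | C=C1CC[C@H]2C(C)(C)[C@@H](OC(C)=O)CC[C@@]2(C)[C@@H]1COc1c(OC)cc2ccc(=O)oc2c1OC | target

## Step count and least certain steps

Total step count: 13. Longest linear sequence: 13 steps (1 → 25); 3, 9 and 22 enter as purchased compounds.

Step 6 (key step). What may go wrong is regiochemical leakage: the enolate may attack the methylene terminus C12 in an SN2′ sense, which is also a six‑membered closure and the main risk, or the primary oxirane carbon C11; enolisation of the hindered C–H may also be slow. The fallback blocks the γ‑terminus with silicon and sets out from 3. Commercial 4‑(trimethylsilyl)but‑3‑yn‑1‑ol F1 is hydrobrominated to (Z)‑3‑bromo‑4‑(trimethylsilyl)but‑3‑en‑1‑ol F2 and converted into (Z)‑(2‑bromo‑4‑iodobut‑1‑en‑1‑yl)trimethylsilane F3. Its dialkylzinc is added to 3 as in step 2 to give the silylated bromoalkenyl enone F4, which is methylated to the trimethyl ketone F5. Coupling with 9 as in step 4 gives the silylated carbinol F6, and closure as in step 5 gives the silylated vinyl oxirane F7. The bulky silyl group at C12 should shut down SN2′ attack, so base‑mediated closure should give the bicyclic vinylsilane F8. Protodesilylation (TFA, CH2Cl2, 0 °C) then returns to the route at 16.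

Step 4. What may go wrong is insufficient catalyst control at the new carbinol carbon, since 2‑bromoalkenes are among the less selective partners. The fallback sets out from 8 and replaces catalyst control by separation and recycling: the ligand‑free CrCl2/NiCl2 coupling gives 11 together with its (4R)‑epimer F9, which are diastereomers and separable. F9 is inverted by Mitsunobu esterification with 4‑nitrobenzoic acid to the (4S)‑4‑nitrobenzoate F10, and methanolysis (K2CO3, MeOH) returns to the route at 11.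

Step 11. What may go wrong is slow substitution at the β‑branched primary carbon, with elimination towards C9 competing. The fallback sets out from 21 and replaces the redox condensation by a two‑stage Williamson ether synthesis: 21 is converted into its methanesulfonate F11, and the caesium salt of 22 (Cs2CO3, DMF, 70 °C) displaces it to return at 23.

Step 12. What may go wrong is poor facial selectivity of hydride delivery if the cis‑decalin reacts through an unexpected conformer, giving the 3‑epimer F12. The fallback replaces substrate control by reagent control: F12 is oxidised back to 23 (Dess–Martin periodinane) and 23 is reduced with a CBS oxazaborolidine and catecholborane, the catalyst antipode chosen for 3S, returning at 24.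

## Further compounds

F1 | step 6 | 4‑(trimethylsilyl)but‑3‑yn‑1‑ol | OCCC#C[Si](C)(C)C
F2 | step 6 | (Z)‑3‑bromo‑4‑(trimethylsilyl)but‑3‑en‑1‑ol | OCC/C(Br)=C/[Si](C)(C)C
F3 | step 6 | (Z)‑(2‑bromo‑4‑iodobut‑1‑en‑1‑yl)trimethylsilane | ICC/C(Br)=C/[Si](C)(C)C
F4 | step 6 | (5R)‑5‑[(3Z)‑3‑bromo‑4‑(trimethylsilyl)but‑3‑en‑1‑yl]‑4,4‑dimethylcyclohex‑2‑en‑1‑one | C[Si](C)(C)/C=C(\Br)CC[C@H]1C(C)(C)C=CC(=O)C1
F5 | step 6 | (5R,6R)‑5‑[(3Z)‑3‑bromo‑4‑(trimethylsilyl)but‑3‑en‑1‑yl]‑4,4,6‑trimethylcyclohex‑2‑en‑1‑one | C[Si](C)(C)/C=C(\Br)CC[C@H]1C(C)(C)C=CC(=O)[C@@H]1C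
F6 | step 6 | (5R,6R)‑5‑[(3Z,4S)‑5‑{[tert‑butyl(dimethyl)silyl]oxy}‑4‑hydroxy‑3‑[(trimethylsilyl)methylidene]pentyl]‑4,4,6‑trimethylcyclohex‑2‑en‑1‑one | C[Si](C)(C)/C=C(\[C@H](O)CO[Si](C)(C)C(C)(C)C)CC[C@H]1C(C)(C)C=CC(=O)[C@@H]1C
F7 | step 6 | (5R,6R)‑4,4,6‑trimethyl‑5‑[(3Z)‑3‑[(2R)‑oxiran‑2‑yl]‑4‑(trimethylsilyl)but‑3‑en‑1‑yl]cyclohex‑2‑en‑1‑one | C[Si](C)(C)/C=C(\[C@@H]2CO2)CC[C@H]1C(C)(C)C=CC(=O)[C@@H]1C
F8 | step 6 | (4aS,7Z,8S,8aR)‑8‑(hydroxymethyl)‑4,4,8a‑trimethyl‑7‑[(trimethylsilyl)methylidene]‑4a,5,6,7,8,8a‑hexahydronaphthalen‑1(4H)‑one | C[Si](C)(C)/C=C1/CC[C@H]2C(C)(C)C=CC(=O)[C@@]2(C)[C@@H]1CO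
F9 | step 4 | (5R,6R)‑5‑[(4R)‑5‑{[tert‑butyl(dimethyl)silyl]oxy}‑4‑hydroxy‑3‑methylidenepentyl]‑4,4,6‑trimethylcyclohex‑2‑en‑1‑one | C=C(CC[C@H]1C(C)(C)C=CC(=O)[C@@H]1C)[C@@H](O)CO[Si](C)(C)C(C)(C)C
F10 | step 4 | (2S)‑1‑{[tert‑butyl(dimethyl)silyl]oxy}‑3‑methylidene‑5‑[(1R,2R)‑2,6,6‑trimethyl‑3‑oxocyclohex‑4‑en‑1‑yl]pentan‑2‑yl 4‑nitrobenzoate | C=C(CC[C@H]1C(C)(C)C=CC(=O)[C@@H]1C)[C@H](OC(=O)c1ccc(cc1)[N+](=O)[O-])CO[Si](C)(C)C(C)(C)C
F11 | step 11 | [(1R,4aR,8aR)‑5,5,8a‑trimethyl‑2‑methylidene‑6‑oxodecahydronaphthalen‑1‑yl]methyl methanesulfonate | C=C1CC[C@H]2C(C)(C)C(=O)CC[C@@]2(C)[C@@H]1COS(C)(=O)=O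
F12 | step 12 | 7‑{[(1R,4aR,6R,8aR)‑6‑hydroxy‑5,5,8a‑trimethyl‑2‑methylidenedecahydronaphthalen‑1‑yl]methoxy}‑6,8‑dimethoxy‑2H‑chromen‑2‑one | C=C1CC[C@H]2C(C)(C)[C@H](O)CC[C@@]2(C)[C@@H]1COc1c(OC)cc2ccc(=O)oc2c1OC
A1 | alternative 1 | 7‑{[(2E,6Z)‑9‑[(2S)‑3,3‑dimethyloxiran‑2‑yl]‑3,7‑dimethylnona‑2,6‑dien‑1‑yl]oxy}‑6,8‑dimethoxy‑2H‑chromen‑2‑one | CC1(C)O[C@H]1CC/C(C)=C\CC/C(C)=C/COc1c(OC)cc2ccc(=O)oc2c1OC
A2 | alternative 2 | (4S)‑4‑[(3Z)‑5‑{[tert‑butyl(dimethyl)silyl]oxy}‑3‑[(trimethylsilyl)methyl]pent‑3‑en‑1‑yl]‑3,5,5‑trimethylcyclohex‑2‑en‑1‑one | C[Si](C)(C)C/C(CC[C@@H]1C(C)=CC(=O)CC1(C)C)=C\CO[Si](C)(C)C(C)(C)C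
A3 | alternative 2 | (4aS,8R,8aR)‑8‑({[tert‑butyl(dimethyl)silyl]oxy}methyl)‑4,4,8a‑trimethyl‑7‑methylideneoctahydronaphthalen‑2(1H)‑one | C=C1CC[C@H]2C(C)(C)CC(=O)C[C@@]2(C)[C@@H]1CO[Si](C)(C)C(C)(C)C
A4 | alternative 3 | 4‑[(1S)‑2‑(benzyloxy)‑1‑(1‑hydroxycyclopropyl)ethyl]‑4‑methylcyclohexa‑2,5‑dien‑1‑one | O=C1C=CC(C)(C=C1)[C@@H](COCc1ccccc1)C1(O)CC1
A5 | alternative 3 | (4aS,5S,8aS)‑5‑[(benzyloxy)methyl]‑4a‑methyl‑4a,5,8,8a‑tetrahydronaphthalene‑2,6(1H,7H)‑dione | O=C1CC[C@H]2CC(=O)C=C[C@@]2(C)[C@H]1COCc1ccccc1
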